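## Retrosynthetic overview

1. The only ring, the 28-membered macrolactone, is closed in the penultimate step where the polyketide chain is released in nature: S→O acyl transfer from a C1 thioester of the open-chain N-(2-hydroxypentanoyl) amino acid to the C2′ hydroxyl. Only the C20/C21/C23 triol is masked; the C9 hydroxyl stays free.
2. The seco ester comes from a B-alkyl Suzuki coupling at C17–C18 (north alkene C18–C24 carrying the hydroxy amide), after a Suzuki coupling at C15–C16 that joins the south alkenyl boronate to an E-bromo-iodo three-carbon linchpin (C16, C17, CH2OMe) which fixes the 16Z geometry.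
3. The south part C1–C15 is built on (R)-epichlorohydrin (C8–C10, gives C9): alkyl–alkyl Suzuki at C5–C6 with a bromo ester from a desymmetrised meso anhydride (C2, C4), and Grignard opening at C10–C11 by a bromide from copper-catalysed asymmetric allylic alkylation (C13).
4. The north part comes from anti-selective γ-borylallylboration of a C21 aldehyde made from ethyl (S)-4-chloro-3-hydroxybutanoate (C23), then azide reduction and acylation with (S)-2-hydroxypentanoic acid from L-norvaline.

Assumption: locants C1–C24 are those of the 24-aminotetracosadienoic acid chain (C1 = lactone carbonyl, C24 = CH2N); C2′ is the carbinol carbon of the 2-hydroxypentanoyl unit.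
Assumption: the sense of induction of the chiral catalysts and reagents in steps 1, 6 and 17 is taken from the usual models; if one proves opposite, its commercial antipode is used in the same step.

## Route

Step 1
Reactants: 1 meso-2,4-dimethylglutaric anhydride [(3R,5S)-3,5-dimethyloxane-2,6-dione]
Product: 2 (2R,4S)-5-methoxy-2,4-dimethyl-5-oxopentanoic acid
Conditions: MeOH (10 eq), (DHQD)2AQN (10 mol%), Et2O, −30 °C
Reagents that add atoms: methanol, CO
Why: Cinchona-alkaloid-catalysed desymmetrising alcoholysis of a meso anhydride delivers methanol to one enantiotopic carbonyl and so fixes both methyl stereocentres (C2 and C4 of the target, syn) in one operation.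

Step 2
Reactants: 2 (2R,4S)-5-methoxy-2,4-dimethyl-5-oxopentanoic acid
Product: 3 methyl (2S,4R)-5-hydroxy-2,4-dimethylpentanoate
Conditions: BH3·SMe2 (1.2 eq), THF, −10 → 20 °C; aqueous work-up, used at once
Reagents that add atoms: none
Why: Chemoselective borane reduction of the carboxylic acid (via the acyloxyborane) leaves the methyl ester and both stereocentres untouched.

Step 3
Reactants: 3 methyl (2S,4R)-5-hydroxy-2,4-dimethylpentanoate
Product: 4 methyl (2S,4R)-5-bromo-2,4-dimethylpentanoate
Conditions: CBr4, PPh3, CH2Cl2, 0 °C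
Reagents that add atoms: carbon tetrabromide, BrC(Br)(Br)Br
Why: Appel bromination of the primary alcohol under neutral conditions outruns δ-lactonisation and does not touch the stereocentres.

Step 4
Reactants: 5 (R)-epichlorohydrin
Product: 7 (R)-2-allyloxirane, via (R)-1-chloropent-4-en-2-ol 6 (not isolated)
Conditions: vinylMgBr (1.2 eq), CuI (10 mol%), THF, −40 °C; NH4Cl (aq); then powdered NaOH, Et2O, rt
Reagents that add atoms: vinylmagnesium bromide, C=C[Mg]Br
Why: Copper-catalysed Grignard opening at the unsubstituted epoxide carbon followed by base-induced chlorohydrin ring closure (epichlorohydrin linchpin) carries the chiral-pool stereocentre unchanged to what becomes C9.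

Step 5
Reactants: 7 (R)-2-allyloxirane; 4 methyl (2S,4R)-5-bromo-2,4-dimethylpentanoate
Product: 9 methyl (2S,4S)-2,4-dimethyl-8-[(2R)-oxiran-2-yl]octanoate, via B-alkyl-9-BBN adduct 8 (not isolated)
Conditions: 9-BBN (1.1 eq), THF, 0 °C → rt; then 4, Pd(OAc)2 (5 mol%), PCy3 (10 mol%), K3PO4·H2O, THF, rt → 40 °C
Reagents that add atoms: none
Why: Anti-Markovnikov hydroboration followed by Fu-type alkyl–alkyl Suzuki–Miyaura coupling (the bulky electron-rich phosphine suppresses β-hydride elimination) forms C5–C6 without touching the epoxide, the ester or any stereocentre.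

Step 6
Reactants: 10 (E)-1,4-dibromobut-2-ene
Product: 11 (S)-3-(bromomethyl)pent-1-ene
Conditions: EtMgBr (1.15 eq), CuBr·SMe2 (1 mol%), (R,R)-Taniaphos (1.2 mol%), CH2Cl2, −78 °C
Reagents that add atoms: ethylmagnesium bromide, CC[Mg]Br
Why: Copper-catalysed asymmetric allylic alkylation (SN2′, branched-selective) sets the ethyl-bearing stereocentre (C13 of the target) under ligand control and leaves the second bromide as a handle.

Step 7
Reactants: 11 (S)-3-(bromomethyl)pent-1-ene
Product: 13 (R)-3-ethylpent-4-en-1-ol, via Grignard reagent of 11 12 (not isolated)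
Conditions: Mg, THF, 0 °C → rt; then (CH2O)n, 0 °C → rt; NH4Cl (aq)
Reagents that add atoms: formaldehyde (as paraformaldehyde), C=O
Why: Grignard formation and addition to formaldehyde give a one-carbon homologation in which the stereocentre, β to magnesium, is not involved.

Step 8
Reactants: 13 (R)-3-ethylpent-4-en-1-ol
Product: 14 (R)-5-bromo-3-ethylpent-1-ene
Conditions: CBr4, PPh3, CH2Cl2, 0 °C
Reagents that add atoms: carbon tetrabromide, BrC(Br)(Br)Br
Why: Appel bromination of the primary alcohol proceeds without affecting the remote stereocentre or the alkene.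

Step 9
Reactants: 14 (R)-5-bromo-3-ethylpent-1-ene; 9 methyl (2S,4S)-2,4-dimethyl-8-[(2R)-oxiran-2-yl]octanoate
Product: 16 methyl (2S,4S,9R,13R)-13-ethyl-9-hydroxy-2,4-dimethylpentadec-14-enoate, via Grignard reagent of 14 15 (not isolated)
Conditions: 14 (1.5 eq), Mg, THF, rt; then 9, CuI (10 mol%), THF, −40 → −20 °C; NH4Cl (aq)
Reagents that add atoms: none
Why: Copper-catalysed Grignard opening of the terminal epoxide at C10 is much faster at −40 °C than addition to the hindered α-branched methyl ester, and C9 keeps the configuration of the epoxide.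

Step 10
Reactants: 16 methyl (2S,4S,9R,13R)-13-ethyl-9-hydroxy-2,4-dimethylpentadec-14-enoate
Product: 17 methyl (2S,4S,9R,13R,14E)-13-ethyl-9-hydroxy-2,4-dimethyl-15-(4,4,5,5-tetramethyl-1,3,2-dioxaborolan-2-yl)pentadec-14-enoate
Conditions: vinylboronic acid pinacol ester (4 eq), second-generation Hoveyda–Grubbs catalyst (5 mol%), CH2Cl2, 40 °C
Reagents that add atoms: vinylboronic acid pinacol ester, C=CB1OC(C)(C)C(C)(C)O1
Why: Olefin cross-metathesis of the only alkene with a vinyl boronate gives the thermodynamically favoured E-alkenyl boronate (C14=C15) and tolerates the free hydroxyl and the ester.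

Step 11
Reactants: 18 3-methoxyprop-1-yne (methyl propargyl ether)
Product: 19 (E)-2-bromo-1-iodo-3-methoxyprop-1-ene
Conditions: IBr (1.0 eq), CH2Cl2, −78 → 0 °C, dark
Reagents that add atoms: iodine monobromide, IBr
Why: Electrophilic anti iodobromination through the bridged iodonium ion, with Markovnikov delivery of bromide to the internal carbon, gives the E dihalide in which iodine is cis to CH2OMe and thereby preloads the C16=C17 geometry.

Step 12
Reactants: 17 the E-alkenyl pinacol boronate; 19 (E)-2-bromo-1-iodo-3-methoxyprop-1-ene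
Product: 20 methyl (2S,4S,9R,13R,14E,16E)-17-bromo-13-ethyl-9-hydroxy-18-methoxy-2,4-dimethyloctadeca-14,16-dienoate
Conditions: Pd(dppf)Cl2 (5 mol%), AsPh3 (10 mol%), Cs2CO3 (3 eq), DMF/H2O, 20 °C
Reagents that add atoms: none
Why: Suzuki–Miyaura coupling is chemoselective for the alkenyl iodide over the alkenyl bromide and stereoretentive at both partners, so C15 ends cis to CH2OMe (the 16E descriptor is only due to bromine priority).

Step 13
Reactants: 21 L-norvaline
Product: 22 (S)-2-hydroxypentanoic acid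
Conditions: NaNO2, 0.5 M H2SO4 (aq), 0 °C → rt
Reagents that add atoms: water, O
Why: Diazotisation of the α-amino acid proceeds with double inversion through the α-lactone and so gives the hydroxy acid with net retention.

Step 14
Reactants: 23 ethyl (S)-4-chloro-3-hydroxybutanoate
Product: 24 ethyl (S)-4-azido-3-hydroxybutanoate
Conditions: NaN3, DMF, 90 °C
Reagents that add atoms: sodium azide, [Na+].[N-]=[N+]=[N-]
Why: SN2 displacement at the primary carbon installs the C24 nitrogen without touching the carbinol stereocentre (C23 of the target).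

Step 15
Reactants: 24 ethyl (S)-4-azido-3-hydroxybutanoate
Product: 25 ethyl (S)-4-azido-3-[(tert-butyldimethylsilyl)oxy]butanoate
Conditions: TBSCl, imidazole, DMF, rt
Reagents that add atoms: tert-butyldimethylsilyl chloride, CC(C)(C)[Si](C)(C)Cl
Why: Standard silylation masks the C23 hydroxyl, which would otherwise compete in the later lactonisation and cause β-elimination at the aldehyde stage.

Step 16
Reactants: 25 ethyl (S)-4-azido-3-[(tert-butyldimethylsilyl)oxy]butanoate
Product: 26 (S)-4-azido-3-[(tert-butyldimethylsilyl)oxy]butanal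
Conditions: i-Bu2AlH (1.1 eq), CH2Cl2, −78 °C; potassium sodium tartrate (aq)
Reagents that add atoms: none
Why: Partial ester reduction stops at the aldehyde because the tetrahedral aluminium hemiacetal is stable at −78 °C, and the azide is inert at this temperature.

Step 17
Reactants: 26 (S)-4-azido-3-[(tert-butyldimethylsilyl)oxy]butanal
Product: 28 (3R,4S,6S)-7-azido-6-[(tert-butyldimethylsilyl)oxy]hept-1-ene-3,4-diol, via boron-bound allylation adduct 27 (not isolated)
Conditions: pinacol allenylboronate, (+)-Ipc2BH [from (−)-α-pinene], THF, 0 → 20 °C; then 26, −78 °C → rt; then NaOH (aq), H2O2, 0 °C → rt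
Reagents that add atoms: pinacol allenylboronate, C=C=CB1OC(C)(C)C(C)(C)O1; hydrogen peroxide, OO
Why: Brown-type γ-borylallylboration through a chair Zimmerman–Traxler transition state gives the anti C20/C21 relationship from the E reagent and 21S (hence 20R) from Re-face attack dictated by the isopinocampheyl groups, and the C–B bond is then oxidised with retention to the anti diol.

Step 18
Reactants: 28 (3R,4S,6S)-7-azido-6-[(tert-butyldimethylsilyl)oxy]hept-1-ene-3,4-diol
Product: 29 (4R,5S)-5-[(2S)-3-azido-2-[(tert-butyldimethylsilyl)oxy]propyl]-4-ethenyl-2,2-dimethyl-1,3-dioxolane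
Conditions: 2,2-dimethoxypropane, PPTS (cat.), CH2Cl2, rt
Reagents that add atoms: 2,2-dimethoxypropane, COC(C)(C)OC
Why: Acid-catalysed transketalisation protects the anti 1,2-diol as its cis-dioxolane, so the whole triol is masked by two groups that fall off together at the end.

Step 19
Reactants: 29 the azido acetonide; 22 (S)-2-hydroxypentanoic acid
Product: 31 (2S)-N-[(2S)-2-[(tert-butyldimethylsilyl)oxy]-3-[(4S,5R)-5-ethenyl-2,2-dimethyl-1,3-dioxolan-4-yl]propyl]-2-hydroxypentanamide, via primary amine 30 (not isolated)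
Conditions: PPh3, THF/H2O, 50 °C; concentrate; then 22, EDC·HCl, HOBt, CH2Cl2, 0 °C → rt
Reagents that add atoms: none
Why: Staudinger reduction followed by carbodiimide amide coupling acylates the amine far faster than the secondary hydroxyl of the acid, and the HOBt ester suppresses epimerisation at C2′.

Step 20
Reactants: 31 the north alkene; 20 the south bromodiene
Product: 33 methyl (2S,4S,9R,13R,14E,16Z,20R,21S,23S)-13-ethyl-9-hydroxy-24-[(2S)-2-hydroxypentanamido]-20,21-(isopropylidenedioxy)-17-(methoxymethyl)-2,4-dimethyl-23-[(tert-butyldimethylsilyl)oxy]tetracosa-14,16-dienoate, via B-alkyl-9-BBN adduct 32 (not isolated)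
Conditions: 31, 9-BBN (2.5 eq, the excess covers O-borylation of the free hydroxyl), THF, 0 °C → rt; then 20, Pd(dppf)Cl2 (10 mol%), AsPh3, Cs2CO3, DMF/H2O, rt → 45 °C
Reagents that add atoms: none
Why: B-alkyl Suzuki–Miyaura coupling replaces the alkenyl bromide with retention, giving the (14E,16Z)-diene with CH2OMe cis to C15 and completing the carbon chain.

Step 21
Reactants: 33 the seco methyl ester
Product: 34 (2S,4S,9R,13R,14E,16Z,20R,21S,23S)-13-ethyl-9-hydroxy-24-[(2S)-2-hydroxypentanamido]-20,21-(isopropylidenedioxy)-17-(methoxymethyl)-2,4-dimethyl-23-[(tert-butyldimethylsilyl)oxy]tetracosa-14,16-dienoic acid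
Conditions: LiOH·H2O (5 eq), THF/MeOH/H2O, rt; then 0.5 M HCl to pH 4, 0 °C
Reagents that add atoms: lithium hydroxide, [Li+].[OH-]
Why: Saponification of the methyl ester at room temperature leaves the amide, silyl ether and acetonide intact and does not epimerise C2.

Step 22
Reactants: 34 the seco acid
Product: 36 20,21-O-isopropylidene-23-O-(tert-butyldimethylsilyl) derivative of 37 (protected 28-membered macrolactone), via S-(pyridin-2-yl) thioester 35 (not isolated)
Conditions: 2,2′-dipyridyl disulfide, PPh3, toluene, rt; then syringe-pump addition (10 h) to AgOTf (3 eq), 2,6-di-tert-butyl-4-methylpyridine, toluene (final 1 mM), 25 → 40 °C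
Reagents that add atoms: none
Why: Corey–Nicolaou thioester formation and Gerlach silver activation reproduce the S→O acyl transfer of chain release, with the C2′ hydroxyl closing the strain-free 28-membered ring while the unprotected C9 hydroxyl could only form a strained 10-membered lactone, and no stereocentre is touched.

Step 23
Reactants: 36 the protected macrolactone
Product: 37 CNP0221503.3
Conditions: HF (48% aq), MeCN, 0 °C → rt
Reagents that add atoms: none
Why: Aqueous hydrofluoric acid cleaves the silyl ether and hydrolyses the cis-acetonide in one global deprotection that leaves the lactone, amide, allylic ether and diene intact.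

## Compound list

1 | meso-2,4-dimethylglutaric anhydride [(3R,5S)-3,5-dimethyloxane-2,6-dione] | O=C1OC(=O)[C@H](C)C[C@@H]1C | starting material
2 | (2R,4S)-5-methoxy-2,4-dimethyl-5-oxopentanoic acid | COC(=O)[C@@H](C)C[C@@H](C)C(O)=O | intermediate
3 | methyl (2S,4R)-5-hydroxy-2,4-dimethylpentanoate | COC(=O)[C@@H](C)C[C@@H](C)CO | intermediate
4 | methyl (2S,4R)-5-bromo-2,4-dimethylpentanoate | COC(=O)[C@@H](C)C[C@@H](C)CBr | intermediate
5 | (R)-epichlorohydrin | ClC[C@H]1CO1 | starting material
6 | (R)-1-chloropent-4-en-2-ol | C=CC[C@@H](O)CCl | intermediate (not isolated)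
7 | (R)-2-allyloxirane | C=CC[C@@H]1CO1 | intermediate
8 | 9-[3-[(2R)-oxiran-2-yl]propyl]-9-borabicyclo[3.3.1]nonane | B1(CCC[C@@H]2CO2)C3CCCC1CCC3 | intermediate (not isolated)
9 | methyl (2S,4S)-2,4-dimethyl-8-[(2R)-oxiran-2-yl]octanoate | COC(=O)[C@@H](C)C[C@@H](C)CCCC[C@@H]1CO1 | intermediate
10 | (E)-1,4-dibromobut-2-ene | BrC/C=C/CBr | starting material
11 | (S)-3-(bromomethyl)pent-1-ene | BrC[C@@H](CC)C=C | intermediate
12 | [(2S)-2-ethylbut-3-en-1-yl]magnesium bromide | Br[Mg]C[C@@H](CC)C=C | intermediate (not isolated)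
13 | (R)-3-ethylpent-4-en-1-ol | OCC[C@@H](CC)C=C | intermediate
14 | (R)-5-bromo-3-ethylpent-1-ene | BrCC[C@@H](CC)C=C | intermediate
15 | [(3R)-3-ethylpent-4-en-1-yl]magnesium bromide | Br[Mg]CC[C@@H](CC)C=C | intermediate (not isolated)
16 | methyl (2S,4S,9R,13R)-13-ethyl-9-hydroxy-2,4-dimethylpentadec-14-enoate | COC(=O)[C@@H](C)C[C@@H](C)CCCC[C@@H](O)CCC[C@@H](CC)C=C | intermediate
17 | methyl (2S,4S,9R,13R,14E)-13-ethyl-9-hydroxy-2,4-dimethyl-15-(4,4,5,5-tetramethyl-1,3,2-dioxaborolan-2-yl)pentadec-14-enoate | COC(=O)[C@@H](C)C[C@@H](C)CCCC[C@@H](O)CCC[C@@H](CC)/C=C/B1OC(C)(C)C(C)(C)O1 | intermediate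
18 | 3-methoxyprop-1-yne | COCC#C | starting material
19 | (E)-2-bromo-1-iodo-3-methoxyprop-1-ene | I/C=C(/Br)COC | intermediate
20 | methyl (2S,4S,9R,13R,14E,16E)-17-bromo-13-ethyl-9-hydroxy-18-methoxy-2,4-dimethyloctadeca-14,16-dienoate | COC(=O)[C@@H](C)C[C@@H](C)CCCC[C@@H](O)CCC[C@@H](CC)/C=C/C=C(/Br)COC | intermediate
21 | L-norvaline | CCC[C@H](N)C(O)=O | starting material
22 | (S)-2-hydroxypentanoic acid | CCC[C@H](O)C(O)=O | intermediate
23 | ethyl (S)-4-chloro-3-hydroxybutanoate | CCOC(=O)C[C@H](O)CCl | starting material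
24 | ethyl (S)-4-azido-3-hydroxybutanoate | CCOC(=O)C[C@H](O)CN=[N+]=[N-] | intermediate
25 | ethyl (S)-4-azido-3-[(tert-butyldimethylsilyl)oxy]butanoate | CCOC(=O)C[C@H](O[Si](C)(C)C(C)(C)C)CN=[N+]=[N-] | intermediate
26 | (S)-4-azido-3-[(tert-butyldimethylsilyl)oxy]butanal | O=CC[C@H](O[Si](C)(C)C(C)(C)C)CN=[N+]=[N-] | intermediate
27 | allylation adduct: C21 O-diisopinocampheylborinate and C20 pinacol boronate of 28 | C=C[C@@H](B1OC(C)(C)C(C)(C)O1)[C@@H](OB([C@H]1C[C@H]2C[C@@H]([C@@H]1C)C2(C)C)[C@H]1C[C@H]2C[C@@H]([C@@H]1C)C2(C)C)C[C@H](O[Si](C)(C)C(C)(C)C)CN=[N+]=[N-] | intermediate (not isolated)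
28 | (3R,4S,6S)-7-azido-6-[(tert-butyldimethylsilyl)oxy]hept-1-ene-3,4-diol | C=C[C@@H](O)[C@@H](O)C[C@H](O[Si](C)(C)C(C)(C)C)CN=[N+]=[N-] | intermediate
29 | (4R,5S)-5-[(2S)-3-azido-2-[(tert-butyldimethylsilyl)oxy]propyl]-4-ethenyl-2,2-dimethyl-1,3-dioxolane | C=C[C@H]1OC(C)(C)O[C@H]1C[C@H](O[Si](C)(C)C(C)(C)C)CN=[N+]=[N-] | intermediate
30 | (2S)-2-[(tert-butyldimethylsilyl)oxy]-3-[(4S,5R)-5-ethenyl-2,2-dimethyl-1,3-dioxolan-4-yl]propan-1-amine | C=C[C@H]1OC(C)(C)O[C@H]1C[C@H](O[Si](C)(C)C(C)(C)C)CN | intermediate (not isolated)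
31 | (2S)-N-[(2S)-2-[(tert-butyldimethylsilyl)oxy]-3-[(4S,5R)-5-ethenyl-2,2-dimethyl-1,3-dioxolan-4-yl]propyl]-2-hydroxypentanamide | C=C[C@H]1OC(C)(C)O[C@H]1C[C@H](O[Si](C)(C)C(C)(C)C)CNC(=O)[C@@H](O)CCC | intermediate
32 | B-alkyl-9-BBN adduct of 31 (boron on C18) | B1(CC[C@H]2OC(C)(C)O[C@H]2C[C@H](O[Si](C)(C)C(C)(C)C)CNC(=O)[C@@H](O)CCC)C3CCCC1CCC3 | intermediate (not isolated)
33 | methyl (2S,4S,9R,13R,14E,16Z,20R,21S,23S)-13-ethyl-9-hydroxy-24-[(2S)-2-hydroxypentanamido]-20,21-(isopropylidenedioxy)-17-(methoxymethyl)-2,4-dimethyl-23-[(tert-butyldimethylsilyl)oxy]tetracosa-14,16-dienoate | COC(=O)[C@@H](C)C[C@@H](C)CCCC[C@@H](O)CCC[C@@H](CC)/C=C/C=C(\COC)CC[C@H]1OC(C)(C)O[C@H]1C[C@H](O[Si](C)(C)C(C)(C)C)CNC(=O)[C@@H](O)CCC | intermediate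
34 | the corresponding C1 carboxylic acid (protected seco acid) | OC(=O)[C@@H](C)C[C@@H](C)CCCC[C@@H](O)CCC[C@@H](CC)/C=C/C=C(\COC)CC[C@H]1OC(C)(C)O[C@H]1C[C@H](O[Si](C)(C)C(C)(C)C)CNC(=O)[C@@H](O)CCC | intermediate
35 | S-(pyridin-2-yl) thioester of 34 | O=C(Sc1ccccn1)[C@@H](C)C[C@@H](C)CCCC[C@@H](O)CCC[C@@H](CC)/C=C/C=C(\COC)CC[C@H]1OC(C)(C)O[C@H]1C[C@H](O[Si](C)(C)C(C)(C)C)CNC(=O)[C@@H](O)CCC | intermediate (not isolated)
36 | 20,21-O-isopropylidene-23-O-(tert-butyldimethylsilyl) derivative of 37 | CCC[C@@H]1OC(=O)[C@@H](C)C[C@@H](C)CCCC[C@@H](O)CCC[C@@H](CC)/C=C/C=C(\COC)CC[C@H]2OC(C)(C)O[C@H]2C[C@H](O[Si](C)(C)C(C)(C)C)CNC1=O | intermediate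
37 | CNP0221503.3 (2′S,2S,4S,9R,13R,14E,16Z,20R,21S,23S) | CCC[C@@H]1OC(=O)[C@@H](C)C[C@@H](C)CCCC[C@@H](O)CCC[C@@H](CC)/C=C/C=C(\COC)CC[C@@H](O)[C@@H](O)C[C@H](O)CNC1=O | target

## Step count and risks

Total steps: 23. Longest linear sequence: 11 (steps 1, 2, 3, 5, 9, 10, 12, 20, 21, 22, 23, from compound 1).

Steps most likely to fail:

**Step 5 (alkyl–alkyl Suzuki with a β-branched primary bromide).** Oxidative addition is slow and β-hydride elimination may win. The fallback sets out from 4 and comes back at 9. Bromide 4 is coupled with pent-4-enylmagnesium bromide under Li2CuCl4 catalysis (THF, −20 °C, Kochi-type sp3–sp3 coupling) to give methyl (2S,4S)-2,4-dimethyldec-9-enoate F1. Epoxidation with mCPBA gives the C9-epimeric methyl (2S,4S)-2,4-dimethyl-8-(oxiran-2-yl)octanoate F2. Hydrolytic kinetic resolution with the Jacobsen complex (salen)Co(OAc) (trivalent cobalt, the enantiomer that hydrolyses the 9S epimer) and 0.55 eq water leaves 9, and the 9S epimer is removed as its diol. This replaces the chiral-pool C9 by a resolved one and the palladium coupling by a Grignard coupling.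

**Step 12 (Suzuki coupling on the vicinal bromo-iodo linchpin).** After oxidative addition the alkenylpalladium carries a trans β-bromide and may collapse to methyl propargyl ether, or both halides may couple; the regiochemistry of step 11 feeds the same risk. The fallback sets out from 16 and comes back at 33, building the trisubstituted olefin from a geminal dibromide instead. Cross-metathesis of 16 with crotonaldehyde (second-generation Hoveyda–Grubbs catalyst) gives methyl (2S,4S,9R,13R,14E)-13-ethyl-9-hydroxy-2,4-dimethyl-16-oxohexadec-14-enoate F3. Ph3P=CBr2 (from Ph3P+CHBr2 Br− and KOtBu, THF, 0 °C) converts it into methyl (2S,4S,9R,13R,14E)-17,17-dibromo-13-ethyl-9-hydroxy-2,4-dimethylheptadeca-14,16-dienoate F4. Trans-selective B-alkyl Suzuki coupling with borane 32 (Pd(dppf)Cl2, AsPh3, Cs2CO3, DMF/H2O) replaces only the bromine trans to C15 and gives the (14E,16Z)-17-bromo analogue of 33 F5. Stille coupling with Bu3SnCH2OMe (Pd(PPh3)4, CuI, NMP, 60 °C) with retention then gives 33.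

**Step 22 (macrolactonisation with two free hydroxyls).** The C2′ hydroxyl of the hydroxy amide is a weak nucleophile, and the free C9 hydroxyl may give the 10-membered lactone or oligomers. The fallback sets out from 34 and comes back at 37, removing the competing nucleophile and using a mixed anhydride. The unhindered C9 hydroxyl is silylated selectively (TBSCl, imidazole, DMF, 0 °C; K2CO3, MeOH/H2O work-up cleaves the silyl ester) to give the 9-O-(tert-butyldimethylsilyl) seco acid F6. Yamaguchi macrolactonisation (2,4,6-trichlorobenzoyl chloride, Et3N, THF; then DMAP, toluene, 1 mM, 60 °C), now with only the C2′ hydroxyl free, gives the 9,23-bis-O-(tert-butyldimethylsilyl)-20,21-O-isopropylidene macrolactone F7. The aqueous HF treatment of step 23 removes both silyl groups and the acetonide to give 37.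

## Further compounds

F1 | step 5 | methyl (2S,4S)-2,4-dimethyldec-9-enoate | COC(=O)[C@@H](C)C[C@@H](C)CCCCC=C
F2 | step 5 | methyl (2S,4S)-2,4-dimethyl-8-(oxiran-2-yl)octanoate (both C9 epimers) | COC(=O)[C@@H](C)C[C@@H](C)CCCCC1CO1
F3 | step 12 | methyl (2S,4S,9R,13R,14E)-13-ethyl-9-hydroxy-2,4-dimethyl-16-oxohexadec-14-enoate | COC(=O)[C@@H](C)C[C@@H](C)CCCC[C@@H](O)CCC[C@@H](CC)/C=C/C=O
F4 | step 12 | methyl (2S,4S,9R,13R,14E)-17,17-dibromo-13-ethyl-9-hydroxy-2,4-dimethylheptadeca-14,16-dienoate | COC(=O)[C@@H](C)C[C@@H](C)CCCC[C@@H](O)CCC[C@@H](CC)/C=C/C=C(Br)Br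
F5 | step 12 | (14E,16Z)-17-bromo analogue of 33 (bromine in place of CH2OMe) | COC(=O)[C@@H](C)C[C@@H](C)CCCC[C@@H](O)CCC[C@@H](CC)/C=C/C=C(\Br)CC[C@H]1OC(C)(C)O[C@H]1C[C@H](O[Si](C)(C)C(C)(C)C)CNC(=O)[C@@H](O)CCC
F6 | step 22 | 9-O-(tert-butyldimethylsilyl) derivative of 34 | OC(=O)[C@@H](C)C[C@@H](C)CCCC[C@@H](O[Si](C)(C)C(C)(C)C)CCC[C@@H](CC)/C=C/C=C(\COC)CC[C@H]1OC(C)(C)O[C@H]1C[C@H](O[Si](C)(C)C(C)(C)C)CNC(=O)[C@@H](O)CCC
F7 | step 22 | 9-O-(tert-butyldimethylsilyl) derivative of 36 | CCC[C@@H]1OC(=O)[C@@H](C)C[C@@H](C)CCCC[C@@H](O[Si](C)(C)C(C)(C)C)CCC[C@@H](CC)/C=C/C=C(\COC)CC[C@H]2OC(C)(C)O[C@H]2C[C@H](O[Si](C)(C)C(C)(C)C)CNC1=O
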